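## The problem

Compound 25 is a diester in which an all-trans cyclopentane (C1 bearing CH2O-acyl, C2 methyl, C3 O-acyl, C4 H2, C5 a 1,3-dihydroxypropan-2-yl group) carries two identical (3S,4E)-4-formyl-3-(2-oxoethyl)hex-4-enoyl chains, one on the primary and one on the secondary oxygen. The ring stereocentres C5, C1, C2 and C3 are contiguous and can relay into one another. C5 is the anchor, because it bears only carbon and cannot be corrected later; C1 can be equilibrated at the aldehyde level and C3 inverted at the alcohol level. The two C3' centres of the arms lie four and five bonds from the nearest ring stereocentre, so the ring cannot control them; they need reagent control, in the same sense twice. Four aldehydes (two in trisubstituted enals whose α-carbon C4' carries C3'), two esters and a free 1,3-diol exclude base, nucleophiles, oxidants and reductants late in the route, so the arms must travel masked and be released by mild acid at the end. The enabling feature is that in each arm the formyl carbon on C4', C4', C3', the CH2 of the oxoethyl branch and its CHO form a 1,5-dialdehyde. Joined through one oxygen this is a 2-alkoxy-3,4-dihydro-2H-pyran with C3' as ring carbon 4, and that ring is the [4+2] adduct of an enal O=CH–CH=CH–CH2CO2R with a vinyl ether. The ring enol-ether carbon (the future C4') is nucleophilic and can later take up the two-carbon ethylidene unit.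

## Retrosynthesis

**25 to 24.** No skeletal bond is cut. Each 1,5-dialdehyde is closed to a 2,6-dialkoxyoxane, each C4'=CH–CH3 bond is hydrated as a β-methoxyethyl group, and the diol is tied up as an acetonide. This is preferred to a late fourfold oxidation of alcohols, which would generate aldehydes beside the C3' centres in a molecule that tolerates no oxidant. Bis-adduct 24 has no free carbonyl other than the esters. The forward step asks aqueous acid to open three kinds of acetal and expel methanol towards the more stable E-enal without touching the esters.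

**24 to 22 and 23.** The bond between C4' and the ethylidene CH is cut in both arms. In bis-dihydropyran 22 that carbon is the β-carbon of a ring enol ether, the only nucleophilic carbon in the molecule, and two molecules of acetaldehyde dimethyl acetal 23 supply the electrophiles. A Wittig ethylidenation of a ketone would leave the alkene geometry to kinetic chance; here it is settled thermodynamically in the elimination. The forward step needs the oxocarbenium ion from 23 to attack the enol ether faster than the Lewis acid ionises the ring acetal or the acetonide.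

**22 to 20 and 21 (key disconnection).** In each ring the C4–C3 and O1–C2 bonds are cut, giving bis-enal 20 and two molecules of ethyl vinyl ether 21. This removes both rings and all four new stereocentres at once and reduces each arm to a linear five-carbon enal ester. A stepwise Michael–acetalisation would need a preformed enolate equivalent of acetaldehyde and separate control at C3'. The forward reaction needs catalyst-controlled facial selectivity of the same sense in both arms, and the skipped enal–ester must not slip into conjugation.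

**20 to 18 and 19.** The C3=C4 alkene of each 5-oxopent-3-enoate is cut by cross-metathesis, giving bis(but-3-enoate) 18 and two molecules of crotonaldehyde 19. The doubly activated CH2 of the enal ester is too labile to carry as a free acid through an esterification, so the enal is made on the ester. The forward step needs E-selective cross-metathesis to outrun alkene migration and ring closure between the arms.

**18 to 16 and 17.** Both ester C–O bonds are cut, the secondary one at the alkyl carbon, and each hydroxyl takes up one molecule of but-3-enoic acid 17. At C3 the acid displaces an activated oxygen with inversion, so the precursor diol 16 has its C3 hydroxyl cis to the C2 methyl. This allows the C3 oxygen to sit on the same face as the C5 group throughout the core synthesis, where it reinforces facial control. A plain acylation would demand the trans alcohol, which the earlier steps do not deliver.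

**16 to 12.** The C1–H and C2–H bonds are removed and CH2OH is raised to CHO, giving the planar enal 12, with saturated aldehydes 13 and 14 and alcohol 15 on the way forward. In 12 the silyl ether at C3 and the dioxanyl group at C5 shield the same face, so hydrogen must arrive from the other face and set C2. C1 is then set by equilibration, its trans,trans arrangement being the stable one.

**12 to 11 to 9.** The C1=C2 bond is cut as an aldol condensation of keto aldehyde 11, and 11 is reconnected to cyclohexene 9 as its ozonolysis product. A cyclopentene with two stereocentres becomes a carveol-type cyclohexene with the same two, so the ring contraction creates no new stereochemical problem. The forward aldol must proceed through the aldehyde enamine onto the methyl ketone, with the α-silyloxy centre intact.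

**9 to 5 to 1.** Removing the protecting groups (via 8 and 7) leads to diol 5. Its second primary hydroxyl comes from hydroboration of the 1,1-disubstituted alkene, the ring carbinol from 1,2-reduction of the enone, and the allylic oxygen from chlorination of the isopropenyl methyl (3, 2). (S)-Carvone 1 supplies all ten core carbons and the C5 configuration in the correct absolute sense.

## Roads not taken

All three alternatives build only the cyclopentane. Each would still need steps 12–16 for the arms, so the comparison is between core syntheses.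

Alternative 1: The C1–C5 ring bond is cut. Forward, the acyclic enal–alkylidene malonate A1 (dimethyl 2-[(3R,4E)-3-silyloxy-4-methyl-6-oxohex-4-en-1-ylidene]propanedioate) is treated with a chiral imidazolidinone salt and a Hantzsch ester. Hydride goes to C2 and the enamine carbon C1 adds to C5, giving the all-trans formyl malonate A2.
- Merits: the ring and three stereocentres (C2, C1, C5) form in one catalytic operation, the malonate is the latent 1,3-diol, and the aldehyde is the C1 handle.
- Weak points: the alkylidene malonate is itself a good hydride acceptor, so two electrophiles compete for the Hantzsch ester. C2 is set by hydride delivery next to the existing C3 silyl ether, so catalyst and substrate preferences may oppose. The γ-silyloxy iminium ion can lose silanol through its dienamine. A1 needs its own enantioselective carbinol synthesis.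
- Comparison: from A2 the core diol would be reached in fewer operations than from carvone, which is a real advantage. The chosen plan offers in return that every core centre derives from one purchased centre, through steps with reinforcing steric bias or thermodynamic control and without a matched/mismatched question.

Alternative 2: The exocyclic C1–CH2 and C2–CH3 bonds are cut. Forward, the copper-catalysed Grignard reagent (isopropoxydimethylsilyl)methylmagnesium chloride (with CuI) adds to enone A3 ((4R)-4-(2,2-dimethyl-1,3-dioxan-5-yl)cyclopent-2-en-1-one) anti to the C5 group, and the enolate is methylated to give ketone A4.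
- Merits: two C–C bonds and two stereocentres form in one flask, each trans to its neighbour by the normal behaviour of 4-substituted cyclopentenones. A3 is accessible by catalytic asymmetric allylic alkylation in either hand. Silicon serves as a masked hydroxyl.
- Weak points: methylation of such cyclopentanone enolates competes with proton exchange, which leads to regioisomers and double alkylation. The ketone must then be reduced to the alcohol trans to the adjacent methyl, where small hydrides are only moderately selective. The silane must still be oxidised.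
- Comparison: this is probably the shortest way to the core and it is catalytic in chirality; the chosen route is longer. In return, C3 is set cleanly by a cis-selective enone reduction and then inverted in the esterification itself, and no enolate trapping is required.

Alternative 3: The C2–C3 ring bond is cut. Forward, cathodic one-electron reduction of aldehyde A5 ((3R,4R)-4-[(benzyloxy)methyl]-3-(2,2-dimethyl-1,3-dioxan-5-yl)hex-5-enal) gives a ketyl that closes 5-exo onto the inner vinyl carbon. The exocyclic radical is reduced and protonated to the methyl group of cyclopentanol A6.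
- Merits: the ring, the hydroxyl and the methyl arise in one reagent-free step. The anti relation of oxygen and the new methyl is the usual outcome, and a chair-like transition state with C1 and C5 groups equatorial leads to the all-trans ring.
- Weak points: an unactivated terminal alkene is a slow ketyl acceptor, so pinacol coupling and simple reduction of the aliphatic aldehyde compete. The two contiguous acyclic centres of A5 must be made beforehand. The benzyl ether adds a deprotection.
- Comparison: if the cyclisation performs, the route is of similar length and better in oxidation-state economy. The chosen plan relies on routine thermal reactions without electrochemical equipment and starts from a stereocentre that is bought, not made.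

Key step: step 14

Assumption: CrCl(L) with the ligand from (1R,2S)-1-amino-2-indanol is taken to give the (4S) rings, by analogy with simple β-alkyl enals; if the sense is the reverse, the mirror-image ligand from (1S,2R)-1-amino-2-indanol is used and nothing else changes.

## Route

Step 1
Reactants: 1 (S)-(+)-carvone
Product: 2 (5S)-5-(3-chloroprop-1-en-2-yl)-2-methylcyclohex-2-en-1-one
Conditions: Ca(OCl)2, solid CO2, CH2Cl2/H2O, 0 °C
Reagents that add atoms: calcium hypochlorite, [Ca+2].[O-]Cl.[O-]Cl
Why: Ene-type allylic chlorination by hypochlorous acid formed in the flask; the electron-rich 1,1-disubstituted alkene reacts, the enone alkene is inert and the stereocentre is not involved.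

Step 2
Reactants: 2 (5S)-5-(3-chloroprop-1-en-2-yl)-2-methylcyclohex-2-en-1-one
Product: 3 2-[(1S)-4-methyl-5-oxocyclohex-3-en-1-yl]prop-2-en-1-yl acetate
Conditions: KOAc, NaI (cat.), DMF, 50 °C
Reagents that add atoms: potassium acetate, CC(=O)[O-].[K+]
Why: SN2 displacement of a primary allylic chloride by acetate, assisted by iodide exchange.

Step 3
Reactants: 3 2-[(1S)-4-methyl-5-oxocyclohex-3-en-1-yl]prop-2-en-1-yl acetate
Product: 5 (1S,5S)-5-(3-hydroxyprop-1-en-2-yl)-2-methylcyclohex-2-en-1-ol, via acetoxy-cis-carveol 4 (not isolated)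
Conditions: NaBH4, CeCl3·7H2O, MeOH, −20 °C; then K2CO3 (2 equiv), rt
Reagents that add atoms: none
Why: Luche 1,2-reduction; axial hydride delivery to the half-chair with the C5 group equatorial gives the alcohol cis to that group, as for carvone itself, and the acetate is then removed in the same pot by base-mediated methanolysis.

Step 4
Reactants: 5 (1S,5S)-5-(3-hydroxyprop-1-en-2-yl)-2-methylcyclohex-2-en-1-ol
Product: 7 2-[(1S,5S)-5-hydroxy-4-methylcyclohex-3-en-1-yl]propane-1,3-diol, via tris(9-BBN) adduct 6 (not isolated)
Conditions: 9-BBN (3.3 equiv), THF, 0 °C to rt; then NaOH aq, H2O2, 0 °C to rt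
Reagents that add atoms: hydrogen peroxide, OO
Why: Hydroboration–oxidation; 9-BBN first converts both hydroxyls into borinic esters and then adds anti-Markovnikov to the 1,1-disubstituted alkene much faster than to the trisubstituted ring alkene; the new CH carries two identical CH2OH arms, so no stereocentre arises.

Step 5
Reactants: 7 2-[(1S,5S)-5-hydroxy-4-methylcyclohex-3-en-1-yl]propane-1,3-diol
Product: 8 (1S,5S)-5-(2,2-dimethyl-1,3-dioxan-5-yl)-2-methylcyclohex-2-en-1-ol
Conditions: Me2C(OMe)2, PPTS (cat.), acetone, rt
Reagents that add atoms: 2,2-dimethoxypropane, COC(C)(C)OC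
Why: Transketalisation closes the six-membered 1,3-dioxane on the 1,3-diol; the remote secondary hydroxyl cannot form a ring and stays free, and the weak acid does not ionise the allylic alcohol.

Step 6
Reactants: 8 (1S,5S)-5-(2,2-dimethyl-1,3-dioxan-5-yl)-2-methylcyclohex-2-en-1-ol
Product: 9 tert-butyl{[(1S,5S)-5-(2,2-dimethyl-1,3-dioxan-5-yl)-2-methylcyclohex-2-en-1-yl]oxy}dimethylsilane
Conditions: TBSCl, imidazole, DMF, rt
Reagents that add atoms: tert-butyldimethylsilyl chloride, CC(C)(C)[Si](C)(C)Cl
Why: Standard silylation of a secondary allylic alcohol; the bulky silyl ether prevents lactol formation after ring cleavage and later shields one ring face.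

Step 7
Reactants: 9 tert-butyl{[(1S,5S)-5-(2,2-dimethyl-1,3-dioxan-5-yl)-2-methylcyclohex-2-en-1-yl]oxy}dimethylsilane
Product: 11 (3R,5S)-5-{[tert-butyl(dimethyl)silyl]oxy}-3-(2,2-dimethyl-1,3-dioxan-5-yl)-6-oxoheptanal, via secondary ozonide 10 (not isolated)
Conditions: O3, CH2Cl2, −78 °C; then Me2S, −78 °C to rt
Reagents that add atoms: ozone, [O-][O+]=O
Why: Ozonolysis with reductive work-up of the only alkene left; ketal and silyl ether are inert and neither stereocentre is touched.

Step 8
Reactants: 11 (3R,5S)-5-{[tert-butyl(dimethyl)silyl]oxy}-3-(2,2-dimethyl-1,3-dioxan-5-yl)-6-oxoheptanal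
Product: 12 (3S,5S)-3-{[tert-butyl(dimethyl)silyl]oxy}-5-(2,2-dimethyl-1,3-dioxan-5-yl)-2-methylcyclopent-1-ene-1-carbaldehyde
Conditions: piperidine, AcOH (0.3 equiv each), toluene, 60 °C
Reagents that add atoms: none
Why: Amine-catalysed intramolecular aldol condensation; the enamine of the aldehyde adds 5-exo to the methyl ketone and dehydration to the tetrasubstituted enal makes it irreversible, as in the ring contraction of the analogous keto aldehyde from limonene; the alternative aldol through the silyloxy-bearing carbon cannot dehydrate and reverts.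

Step 9
Reactants: 12 (3S,5S)-3-{[tert-butyl(dimethyl)silyl]oxy}-5-(2,2-dimethyl-1,3-dioxan-5-yl)-2-methylcyclopent-1-ene-1-carbaldehyde
Product: 13 (1R,2R,3S,5S)-3-{[tert-butyl(dimethyl)silyl]oxy}-5-(2,2-dimethyl-1,3-dioxan-5-yl)-2-methylcyclopentane-1-carbaldehyde
Conditions: H2 (1 atm), Pd/C (10%), EtOAc, rt
Reagents that add atoms: none
Why: Heterogeneous syn hydrogenation of a conjugated tetrasubstituted alkene; the silyl ether at C3 and the dioxanyl group at C5 block the same face, so both hydrogens arrive from the other face and C2 receives its methyl on the face of the C5 group, as the target requires.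

Step 10
Reactants: 13 (1R,2R,3S,5S)-3-{[tert-butyl(dimethyl)silyl]oxy}-5-(2,2-dimethyl-1,3-dioxan-5-yl)-2-methylcyclopentane-1-carbaldehyde
Product: 15 [(1S,2R,3S,5R)-3-{[tert-butyl(dimethyl)silyl]oxy}-5-(2,2-dimethyl-1,3-dioxan-5-yl)-2-methylcyclopentyl]methanol, via trans-aldehyde 14 (not isolated)
Conditions: K2CO3 (0.5 equiv), MeOH, rt; then NaBH4, 0 °C
Reagents that add atoms: none
Why: Base-mediated epimerisation through the enolate moves the formyl group from the all-cis arrangement to the position trans to both neighbours (thermodynamic control at C1), and borohydride reduction then fixes that centre as the primary alcohol.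

Step 11
Reactants: 15 [(1S,2R,3S,5R)-3-{[tert-butyl(dimethyl)silyl]oxy}-5-(2,2-dimethyl-1,3-dioxan-5-yl)-2-methylcyclopentyl]methanol
Product: 16 (1S,2R,3S,4R)-4-(2,2-dimethyl-1,3-dioxan-5-yl)-3-(hydroxymethyl)-2-methylcyclopentan-1-ol
Conditions: Bu4NF, THF, rt
Reagents that add atoms: none
Why: Fluoride-induced desilylation; the acetonide is stable to fluoride and no stereocentre is affected.

Step 12
Reactants: 16 (1S,2R,3S,4R)-4-(2,2-dimethyl-1,3-dioxan-5-yl)-3-(hydroxymethyl)-2-methylcyclopentan-1-ol; 17 but-3-enoic acid
Product: 18 [(1S,2R,3R,5R)-3-(but-3-enoyloxy)-5-(2,2-dimethyl-1,3-dioxan-5-yl)-2-methylcyclopentyl]methyl but-3-enoate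
Conditions: 17 (2.4 equiv), PPh3, DIAD (3 equiv each), THF, 0 °C to rt
Reagents that add atoms: but-3-enoic acid (second molecule of 17, for the second hydroxyl), C=CCC(=O)O
Why: Double Mitsunobu esterification that consumes two molecules of 17; the primary hydroxyl is acylated first, then the C3 oxyphosphonium ion is displaced by but-3-enoate from the face opposite to oxygen (SN2), which inverts C3 to trans to the C2 methyl and completes the all-trans ring; the near-neutral medium keeps the β,γ-alkene out of conjugation.

Step 13
Reactants: 18 [(1S,2R,3R,5R)-3-(but-3-enoyloxy)-5-(2,2-dimethyl-1,3-dioxan-5-yl)-2-methylcyclopentyl]methyl but-3-enoate; 19 crotonaldehyde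
Product: 20 [(1S,2R,3R,5R)-5-(2,2-dimethyl-1,3-dioxan-5-yl)-2-methyl-3-{[(3E)-5-oxopent-3-enoyl]oxy}cyclopentyl]methyl (3E)-5-oxopent-3-enoate
Conditions: 19 (10 equiv), RuCl2(H2IMes)(PCy3)(=CHPh) (second-generation Grubbs catalyst, 5 mol%), 1,4-benzoquinone (10 mol%), CH2Cl2, 40 °C
Reagents that add atoms: crotonaldehyde (second molecule of 19, for the second arm), C/C=C/C=O
Why: Twofold olefin cross-metathesis of the terminal alkenes with an electron-poor partner, one molecule of 19 per arm, gives the E-enals with loss of propene; excess crotonaldehyde suppresses ring closure between the arms and benzoquinone suppresses hydride-mediated alkene migration.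

Step 14
Reactants: 20 [(1S,2R,3R,5R)-5-(2,2-dimethyl-1,3-dioxan-5-yl)-2-methyl-3-{[(3E)-5-oxopent-3-enoyl]oxy}cyclopentyl]methyl (3E)-5-oxopent-3-enoate; 21 ethyl vinyl ether
Product: 22 [(1S,2R,3R,5R)-5-(2,2-dimethyl-1,3-dioxan-5-yl)-3-({2-[(2R,4S)-2-ethoxy-3,4-dihydro-2H-pyran-4-yl]acetyl}oxy)-2-methylcyclopentyl]methyl 2-[(2R,4S)-2-ethoxy-3,4-dihydro-2H-pyran-4-yl]acetate (both rings cis-2,4)
Conditions: 21 (20 equiv, also the solvent), CrCl(L) (10 mol%; L = dianion of the Schiff base from 3-(1-adamantyl)-2-hydroxy-5-methylbenzaldehyde and (1R,2S)-1-amino-2-indanol), 4 Å MS, rt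
Reagents that add atoms: ethyl vinyl ether (second molecule of 21, for the second arm), C=COCC
Why: The trivalent-chromium Lewis acid CrCl(L) binds the aldehyde oxygen of each arm and lowers the LUMO of the O=CH–CH=CH 1-oxadiene, which combines with the electron-rich alkene of 21 in a concerted, asynchronous inverse-electron-demand hetero-Diels–Alder reaction, C–C bond formation at the β-carbon running ahead of O–C bond formation. The closest known reaction is the cycloaddition of simple (E)-β-alkyl enals with ethyl vinyl ether under the same class of catalyst, applied here twice on one substrate. Each ring closes by intermolecular [4+2] cycloaddition, one molecule of 21 per arm, the pyran C4–C3 and O1–C2 bonds forming in one event to give a 3,4-dihydro-2H-pyran. The C4 centre of each ring, the future C3', is set by the catalyst, whose indanyl and adamantyl groups leave one face of the bound oxadiene open. The C2 acetal centre follows from the endo orientation of the ethoxy group and is therefore cis to the C4 substituent. The step needs the same facial sense in both arms; the CH2CO2 spacers make each enal an ordinary unbranched β-alkyl enal that the ring stereocentres, four and five bonds from the reacting β-carbons, cannot override. It also needs the aldehyde and not the ester carbonyl to serve as heterodiene and the skipped enal–ester to stay unconjugated, which the higher Lewis basicity of the aldehyde and the base-free medium secure. The C2 configuration is of no consequence because that carbon becomes an aldehyde in step 16.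

Step 15
Reactants: 22 [(1S,2R,3R,5R)-5-(2,2-dimethyl-1,3-dioxan-5-yl)-3-({2-[(2R,4S)-2-ethoxy-3,4-dihydro-2H-pyran-4-yl]acetyl}oxy)-2-methylcyclopentyl]methyl 2-[(2R,4S)-2-ethoxy-3,4-dihydro-2H-pyran-4-yl]acetate; 23 acetaldehyde dimethyl acetal
Product: 24 [(1S,2R,3R,5R)-5-(2,2-dimethyl-1,3-dioxan-5-yl)-3-({2-[(4S)-6-ethoxy-2-methoxy-3-(1-methoxyethyl)oxan-4-yl]acetyl}oxy)-2-methylcyclopentyl]methyl 2-[(4S)-6-ethoxy-2-methoxy-3-(1-methoxyethyl)oxan-4-yl]acetate (mixture at the acetal and methoxyethyl carbons)
Conditions: 23 (10 equiv), BF3·OEt2 (0.2 equiv), CH2Cl2, −78 °C; Et3N quench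
Reagents that add atoms: acetaldehyde dimethyl acetal (second molecule of 23, for the second ring), CC(OC)OC
Why: Lewis-acid-catalysed addition of an acetal to an enol ether (Müller-Cunradi–Pieroh type, known for cyclic enol ethers), one molecule of 23 per ring; the methoxyethyl cation from 23 attacks the enol-ether β-carbon and methoxide caps the ring oxocarbenium ion, forming the C4'–C bond; the new centres and any ethoxy/methoxy exchange are irrelevant because all are erased in step 16, and C4 of the ring is not involved.

Step 16
Reactants: 24 [(1S,2R,3R,5R)-5-(2,2-dimethyl-1,3-dioxan-5-yl)-3-({2-[(4S)-6-ethoxy-2-methoxy-3-(1-methoxyethyl)oxan-4-yl]acetyl}oxy)-2-methylcyclopentyl]methyl 2-[(4S)-6-ethoxy-2-methoxy-3-(1-methoxyethyl)oxan-4-yl]acetate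
Product: 25 [(1S,2R,3R,5R)-5-(1,3-dihydroxypropan-2-yl)-3-{[(3S,4E)-4-formyl-3-(2-oxoethyl)hex-4-enoyl]oxy}-2-methylcyclopentyl]methyl (3S,4E)-4-formyl-3-(2-oxoethyl)hex-4-enoate
Conditions: 1 M HCl aq/THF, rt
Reagents that add atoms: water, O
Why: Acid hydrolysis opens both cyclic bis-acetals to 1,5-dialdehydes and removes the acetonide, and the β-methoxy aldehydes lose methanol through their enols to give the conjugated enals, the E isomer (methyl trans to formyl) being the thermodynamic one; C3' is not α to any carbonyl and keeps its configuration.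

## Compound list

1 | (S)-(+)-carvone, (5S)-2-methyl-5-(prop-1-en-2-yl)cyclohex-2-en-1-one | CC(=C)[C@H]1CC=C(C)C(=O)C1 | starting material
2 | (5S)-5-(3-chloroprop-1-en-2-yl)-2-methylcyclohex-2-en-1-one | ClCC(=C)[C@H]1CC=C(C)C(=O)C1 | intermediate
3 | 2-[(1S)-4-methyl-5-oxocyclohex-3-en-1-yl]prop-2-en-1-yl acetate | CC(=O)OCC(=C)[C@H]1CC=C(C)C(=O)C1 | intermediate
4 | 2-[(1S,5S)-5-hydroxy-4-methylcyclohex-3-en-1-yl]prop-2-en-1-yl acetate | CC(=O)OCC(=C)[C@H]1CC=C(C)[C@@H](O)C1 | intermediate (not isolated)
5 | (1S,5S)-5-(3-hydroxyprop-1-en-2-yl)-2-methylcyclohex-2-en-1-ol | OCC(=C)[C@H]1CC=C(C)[C@@H](O)C1 | intermediate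
6 | 9-{3-[(9-borabicyclo[3.3.1]nonan-9-yl)oxy]-2-[(1S,5S)-5-[(9-borabicyclo[3.3.1]nonan-9-yl)oxy]-4-methylcyclohex-3-en-1-yl]propyl}-9-borabicyclo[3.3.1]nonane | B1(OCC(CB2C3CCCC2CCC3)[C@H]4CC=C(C)[C@@H](OB5C6CCCC5CCC6)C4)C7CCCC1CCC7 | intermediate (not isolated)
7 | 2-[(1S,5S)-5-hydroxy-4-methylcyclohex-3-en-1-yl]propane-1,3-diol | OCC(CO)[C@H]1CC=C(C)[C@@H](O)C1 | intermediate
8 | (1S,5S)-5-(2,2-dimethyl-1,3-dioxan-5-yl)-2-methylcyclohex-2-en-1-ol | CC1(C)OCC(CO1)[C@H]2CC=C(C)[C@@H](O)C2 | intermediate
9 | tert-butyl{[(1S,5S)-5-(2,2-dimethyl-1,3-dioxan-5-yl)-2-methylcyclohex-2-en-1-yl]oxy}dimethylsilane | CC1(C)OCC(CO1)[C@H]2CC=C(C)[C@@H](O[Si](C)(C)C(C)(C)C)C2 | intermediate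
10 | secondary ozonide of 9, tert-butyl{[4-(2,2-dimethyl-1,3-dioxan-5-yl)-1-methyl-7,8,9-trioxabicyclo[4.2.1]nonan-2-yl]oxy}dimethylsilane (carbinol and side-chain centres as in 9) | CC1(C)OCC(CO1)[C@H]2CC3OOC(C)(O3)[C@@H](O[Si](C)(C)C(C)(C)C)C2 | intermediate (not isolated)
11 | (3R,5S)-5-{[tert-butyl(dimethyl)silyl]oxy}-3-(2,2-dimethyl-1,3-dioxan-5-yl)-6-oxoheptanal | O=CC[C@H](C1COC(C)(C)OC1)C[C@H](O[Si](C)(C)C(C)(C)C)C(C)=O | intermediate
12 | (3S,5S)-3-{[tert-butyl(dimethyl)silyl]oxy}-5-(2,2-dimethyl-1,3-dioxan-5-yl)-2-methylcyclopent-1-ene-1-carbaldehyde | O=CC1=C(C)[C@@H](O[Si](C)(C)C(C)(C)C)C[C@H]1C2COC(C)(C)OC2 | intermediate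
13 | (1R,2R,3S,5S)-3-{[tert-butyl(dimethyl)silyl]oxy}-5-(2,2-dimethyl-1,3-dioxan-5-yl)-2-methylcyclopentane-1-carbaldehyde (all-cis) | O=C[C@H]1[C@@H](C)[C@@H](O[Si](C)(C)C(C)(C)C)C[C@H]1C2COC(C)(C)OC2 | intermediate
14 | (1S,2R,3S,5S)-3-{[tert-butyl(dimethyl)silyl]oxy}-5-(2,2-dimethyl-1,3-dioxan-5-yl)-2-methylcyclopentane-1-carbaldehyde | O=C[C@@H]1[C@@H](C)[C@@H](O[Si](C)(C)C(C)(C)C)C[C@H]1C2COC(C)(C)OC2 | intermediate (not isolated)
15 | [(1S,2R,3S,5R)-3-{[tert-butyl(dimethyl)silyl]oxy}-5-(2,2-dimethyl-1,3-dioxan-5-yl)-2-methylcyclopentyl]methanol | OC[C@@H]1[C@@H](C)[C@@H](O[Si](C)(C)C(C)(C)C)C[C@H]1C2COC(C)(C)OC2 | intermediate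
16 | (1S,2R,3S,4R)-4-(2,2-dimethyl-1,3-dioxan-5-yl)-3-(hydroxymethyl)-2-methylcyclopentan-1-ol | OC[C@@H]1[C@@H](C)[C@@H](O)C[C@H]1C2COC(C)(C)OC2 | intermediate
17 | but-3-enoic acid | C=CCC(=O)O | starting material
18 | [(1S,2R,3R,5R)-3-(but-3-enoyloxy)-5-(2,2-dimethyl-1,3-dioxan-5-yl)-2-methylcyclopentyl]methyl but-3-enoate | C=CCC(=O)OC[C@@H]1[C@@H](C)[C@H](OC(=O)CC=C)C[C@H]1C2COC(C)(C)OC2 | intermediate
19 | crotonaldehyde, (2E)-but-2-enal | C/C=C/C=O | starting material
20 | [(1S,2R,3R,5R)-5-(2,2-dimethyl-1,3-dioxan-5-yl)-2-methyl-3-{[(3E)-5-oxopent-3-enoyl]oxy}cyclopentyl]methyl (3E)-5-oxopent-3-enoate | O=C/C=C/CC(=O)OC[C@@H]1[C@@H](C)[C@H](OC(=O)C/C=C/C=O)C[C@H]1C2COC(C)(C)OC2 | intermediate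
21 | ethyl vinyl ether | C=COCC | starting material
22 | [(1S,2R,3R,5R)-5-(2,2-dimethyl-1,3-dioxan-5-yl)-3-({2-[(2R,4S)-2-ethoxy-3,4-dihydro-2H-pyran-4-yl]acetyl}oxy)-2-methylcyclopentyl]methyl 2-[(2R,4S)-2-ethoxy-3,4-dihydro-2H-pyran-4-yl]acetate | O=C(C[C@H]1C=CO[C@@H](OCC)C1)OC[C@@H]2[C@@H](C)[C@H](OC(=O)C[C@H]3C=CO[C@@H](OCC)C3)C[C@H]2C4COC(C)(C)OC4 | intermediate
23 | acetaldehyde dimethyl acetal, 1,1-dimethoxyethane | CC(OC)OC | starting material
24 | [(1S,2R,3R,5R)-5-(2,2-dimethyl-1,3-dioxan-5-yl)-3-({2-[(4S)-6-ethoxy-2-methoxy-3-(1-methoxyethyl)oxan-4-yl]acetyl}oxy)-2-methylcyclopentyl]methyl 2-[(4S)-6-ethoxy-2-methoxy-3-(1-methoxyethyl)oxan-4-yl]acetate | O=C(C[C@@H]1CC(OCC)OC(OC)C1C(C)OC)OC[C@@H]2[C@@H](C)[C@H](OC(=O)C[C@@H]3CC(OCC)OC(OC)C3C(C)OC)C[C@H]2C4COC(C)(C)OC4 | intermediate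
25 | [(1S,2R,3R,5R)-5-(1,3-dihydroxypropan-2-yl)-3-{[(3S,4E)-4-formyl-3-(2-oxoethyl)hex-4-enoyl]oxy}-2-methylcyclopentyl]methyl (3S,4E)-4-formyl-3-(2-oxoethyl)hex-4-enoate | C/C=C(/C=O)[C@@H](CC=O)CC(=O)OC[C@@H]1[C@@H](C)[C@H](OC(=O)C[C@H](CC=O)/C(C=O)=C\C)C[C@H]1C(CO)CO | target

## Step count and least certain steps

Total: 16 steps. Longest linear sequence: 16 steps from 1; compounds 17, 19, 21 and 23 are purchased.

**Step 14 (key step).** The most likely failures are incomplete conversion of the second arm and erosion of facial selectivity. The substrate offers many Lewis-basic oxygens to the catalyst, and any minor sense of addition shows up as hard-to-separate diastereomers because two arms react. Slow cycloaddition also gives the skipped enal–ester time to move into conjugation with the ester. Fallback: build the arm on a small molecule and attach it afterwards, setting out from diol 16 and returning at 22. Methyl but-3-enoate F1 is cross-metathesised with 19 to methyl (3E)-5-oxopent-3-enoate F2. The same CrCl(L)-catalysed cycloaddition with 21, now on a single unhindered enal, gives methyl 2-[(2R,4S)-2-ethoxy-3,4-dihydro-2H-pyran-4-yl]acetate F3, whose enantiomeric purity can be checked and, if need be, upgraded before it meets the core. Saponification with LiOH and careful acidification gives 2-[(2R,4S)-2-ethoxy-3,4-dihydro-2H-pyran-4-yl]acetic acid F4. A double Mitsunobu reaction of two molecules of F4 with 16 (PPh3, DIAD) gives 22 with the required inversion at C3.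

**Step 15.** The Lewis acid may ionise the ring 2-ethoxy acetal or exchange the acetonide with 23 instead of activating 23 towards the enol ether, which would lead to oligomers through the ring oxocarbenium ion or to a scrambled protecting group. The later loss of methanol also needs acid strong enough to threaten the product. Fallback, from 22 to 25: Vilsmeier–Haack formylation (POCl3, DMF; NaOAc aq) at the enol-ether β-carbons gives the bis(5-formyl) compound [(1S,2R,3R,5R)-5-(2,2-dimethyl-1,3-dioxan-5-yl)-3-({2-[(2R,4S)-2-ethoxy-5-formyl-3,4-dihydro-2H-pyran-4-yl]acetyl}oxy)-2-methylcyclopentyl]methyl 2-[(2R,4S)-2-ethoxy-5-formyl-3,4-dihydro-2H-pyran-4-yl]acetate F5. MeMgBr at −78 °C adds to the vinylogous formate aldehydes in preference to the esters and gives the bis(1-hydroxyethyl) compound [(1S,2R,3R,5R)-5-(2,2-dimethyl-1,3-dioxan-5-yl)-3-({2-[(2R,4S)-2-ethoxy-5-(1-hydroxyethyl)-3,4-dihydro-2H-pyran-4-yl]acetyl}oxy)-2-methylcyclopentyl]methyl 2-[(2R,4S)-2-ethoxy-5-(1-hydroxyethyl)-3,4-dihydro-2H-pyran-4-yl]acetate F6. Dilute aqueous acid ionises these allylic alcohols with help from the ring oxygen; water adds at the oxygen-bearing carbon and the lactols open, giving the E-enals, the free aldehydes and the diol of 25 under milder conditions than step 16.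

**Step 12.** Displacement at the C3 oxyphosphonium ion, which is flanked by a cis methyl, may be slow with a carboxylic acid of ordinary acidity. Elimination to the cyclopentene, substitution with retention through an acyloxyphosphonium ion, or base-induced migration of the β,γ-alkene could then compete. Fallback, from 16 to 18: Mitsunobu reaction with the more acidic 4-nitrobenzoic acid gives [(1S,2R,3R,5R)-5-(2,2-dimethyl-1,3-dioxan-5-yl)-2-methyl-3-(4-nitrobenzoyloxy)cyclopentyl]methyl 4-nitrobenzoate F7. Methanolysis (K2CO3, MeOH) gives the inverted diol (1R,2R,3S,4R)-4-(2,2-dimethyl-1,3-dioxan-5-yl)-3-(hydroxymethyl)-2-methylcyclopentan-1-ol F8. Carbodiimide esterification with two molecules of 17 (DCC, catalytic DMAP, 0 °C) then gives 18 without any substitution at carbon.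

**Step 9.** Saturation of the tetrasubstituted alkene on palladium may be slow. Alkene migration on the metal could then scramble the face of hydrogen delivery at C2, or the allylic C–O bond could be hydrogenolysed. Fallback, from 12 to 13: 1,2-reduction with i-Bu2AlH gives [(3S,5S)-3-{[tert-butyl(dimethyl)silyl]oxy}-5-(2,2-dimethyl-1,3-dioxan-5-yl)-2-methylcyclopent-1-en-1-yl]methanol F9. Homogeneous hydroxyl-assisted hydrogenation with [Ir(cod)(PCy3)(py)]PF6, which reduces tetrasubstituted alkenes without migration and again from the unshielded face, gives [(1R,2R,3S,5R)-3-{[tert-butyl(dimethyl)silyl]oxy}-5-(2,2-dimethyl-1,3-dioxan-5-yl)-2-methylcyclopentyl]methanol F10. Oxidation with Dess–Martin periodinane returns the all-cis aldehyde 13 for step 10.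

## Further compounds

F1 | step 14 | methyl but-3-enoate | C=CCC(=O)OC
F2 | step 14 | methyl (3E)-5-oxopent-3-enoate | O=C/C=C/CC(=O)OC
F3 | step 14 | methyl 2-[(2R,4S)-2-ethoxy-3,4-dihydro-2H-pyran-4-yl]acetate | COC(=O)C[C@H]1C=CO[C@@H](OCC)C1
F4 | step 14 | 2-[(2R,4S)-2-ethoxy-3,4-dihydro-2H-pyran-4-yl]acetic acid | OC(=O)C[C@H]1C=CO[C@@H](OCC)C1
F5 | step 15 | [(1S,2R,3R,5R)-5-(2,2-dimethyl-1,3-dioxan-5-yl)-3-({2-[(2R,4S)-2-ethoxy-5-formyl-3,4-dihydro-2H-pyran-4-yl]acetyl}oxy)-2-methylcyclopentyl]methyl 2-[(2R,4S)-2-ethoxy-5-formyl-3,4-dihydro-2H-pyran-4-yl]acetate | O=C(C[C@H]1C(C=O)=CO[C@@H](OCC)C1)OC[C@@H]2[C@@H](C)[C@H](OC(=O)C[C@H]3C(C=O)=CO[C@@H](OCC)C3)C[C@H]2C4COC(C)(C)OC4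
F6 | step 15 | [(1S,2R,3R,5R)-5-(2,2-dimethyl-1,3-dioxan-5-yl)-3-({2-[(2R,4S)-2-ethoxy-5-(1-hydroxyethyl)-3,4-dihydro-2H-pyran-4-yl]acetyl}oxy)-2-methylcyclopentyl]methyl 2-[(2R,4S)-2-ethoxy-5-(1-hydroxyethyl)-3,4-dihydro-2H-pyran-4-yl]acetate | O=C(C[C@H]1C(C(C)O)=CO[C@@H](OCC)C1)OC[C@@H]2[C@@H](C)[C@H](OC(=O)C[C@H]3C(C(C)O)=CO[C@@H](OCC)C3)C[C@H]2C4COC(C)(C)OC4
F7 | step 12 | [(1S,2R,3R,5R)-5-(2,2-dimethyl-1,3-dioxan-5-yl)-2-methyl-3-(4-nitrobenzoyloxy)cyclopentyl]methyl 4-nitrobenzoate | O=C(OC[C@@H]1[C@@H](C)[C@H](OC(=O)c2ccc(cc2)[N+](=O)[O-])C[C@H]1C3COC(C)(C)OC3)c4ccc(cc4)[N+](=O)[O-]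
F8 | step 12 | (1R,2R,3S,4R)-4-(2,2-dimethyl-1,3-dioxan-5-yl)-3-(hydroxymethyl)-2-methylcyclopentan-1-ol | OC[C@@H]1[C@@H](C)[C@H](O)C[C@H]1C2COC(C)(C)OC2
F9 | step 9 | [(3S,5S)-3-{[tert-butyl(dimethyl)silyl]oxy}-5-(2,2-dimethyl-1,3-dioxan-5-yl)-2-methylcyclopent-1-en-1-yl]methanol | OCC1=C(C)[C@@H](O[Si](C)(C)C(C)(C)C)C[C@H]1C2COC(C)(C)OC2
F10 | step 9 | [(1R,2R,3S,5R)-3-{[tert-butyl(dimethyl)silyl]oxy}-5-(2,2-dimethyl-1,3-dioxan-5-yl)-2-methylcyclopentyl]methanol | OC[C@H]1[C@@H](C)[C@@H](O[Si](C)(C)C(C)(C)C)C[C@H]1C2COC(C)(C)OC2
A1 | alternative 1 | dimethyl 2-[(3R,4E)-3-{[tert-butyl(dimethyl)silyl]oxy}-4-methyl-6-oxohex-4-en-1-ylidene]propanedioate | O=C/C=C(\C)[C@H](O[Si](C)(C)C(C)(C)C)CC=C(C(=O)OC)C(=O)OC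
A2 | alternative 1 | dimethyl 2-[(1R,2S,3R,4R)-4-{[tert-butyl(dimethyl)silyl]oxy}-2-formyl-3-methylcyclopentyl]propanedioate | O=C[C@@H]1[C@@H](C)[C@H](O[Si](C)(C)C(C)(C)C)C[C@H]1C(C(=O)OC)C(=O)OC
A3 | alternative 2 | (4R)-4-(2,2-dimethyl-1,3-dioxan-5-yl)cyclopent-2-en-1-one | O=C1C=C[C@H](C2COC(C)(C)OC2)C1
A4 | alternative 2 | (2R,3S,4S)-4-(2,2-dimethyl-1,3-dioxan-5-yl)-3-{[dimethyl(propan-2-yloxy)silyl]methyl}-2-methylcyclopentan-1-one | CC(C)O[Si](C)(C)C[C@@H]1[C@@H](C)C(=O)C[C@H]1C2COC(C)(C)OC2
A5 | alternative 3 | (3R,4R)-4-[(benzyloxy)methyl]-3-(2,2-dimethyl-1,3-dioxan-5-yl)hex-5-enal | O=CC[C@@H](C1COC(C)(C)OC1)[C@H](COCc1ccccc1)C=C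
A6 | alternative 3 | (1R,2R,3S,4R)-3-[(benzyloxy)methyl]-4-(2,2-dimethyl-1,3-dioxan-5-yl)-2-methylcyclopentan-1-ol | c3ccccc3COC[C@@H]1[C@@H](C)[C@H](O)C[C@H]1C2COC(C)(C)OC2
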